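At 10 h the flask zeta has to be answered for, but its readings stop at 3.00 h, with monomer in chains at 6.4 %. Carried on in a straight line, that reckoning gives 21.3 % at 10 h.

| setting | zeta | beta | flask |
|---|---|---|---|
| free monomer | 12 mM | 12 mM | 12 mM |
| initiator | 0.24 mM | 0.12 mM | 0.24 mM |
| impurity | 44 µM | 44 µM | 44 µM |
| remark | the very flask that is asked about, followed so far | run made earlier |  |
| time |  |  | 10 h |

| run | time / h | monomer in chains / % | free monomer / % |
|---|---|---|---|
| zeta | 0.667 | 1.5 | 99.2 |
| zeta | 1.33 | 2.9 | 98.2 |
| zeta | 2.00 | 3.9 | 95.9 |
| zeta | 2.50 | 4.3 | 95.4 |
| zeta | 3.00 | 6.4 | 92.9 |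
| beta | 0.333 | 0 | 99.5 |
| beta | 1.00 | 1.1 | 99.5 |
| beta | 2.00 | 1.6 | 98.7 |
| beta | 3.00 | 3.4 | 97.8 |
| beta | 4.00 | 3.6 | 96.4 |

(each reading ± 0.5 percentage points)

- average number of monomer units in a chain (chains begun, living or dead) at 10 h
- part of the free monomer that has reacted at 10 h

- the average divides the monomer in chains by the number of chains begun, living and dead together
- the numbers in the tables scatter with a standard deviation of 0.5 percentage points
- the earlier runs do not show the number of chains; that part of a forecast is a guess

The average in zeta then hangs on the number of chains begun, and two extreme flasks can be solved in the head. In the first, the impurity harms nothing, so chains begun equal the 0.24 mM of initiator, dp is 10.7, and zeta runs 2.00 times as fast as beta. In the second, each impurity removes one initiator at once, which leaves the chain budget, c(initiator) minus c(impurity), here 0.196 mM, usually called the effective initiator concentration. Then dp is 13.1, and the rate ratio is 2.58. The readings at 3.00 h give a ratio of 1.88, which a scatter of 0.5 percentage points cannot place. This reckoning puts the dp of zeta between the extremes.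

The forecast says dp 10.5 and c 19 %, both below this reckoning, and adds: “Slow initiation would give fewer chains and a higher dp”.

The simulation gives dp 13.7 and c 20.4 %.

    free monomer + initiator → living end + monomer in chains (k = 71.4 M⁻¹ h⁻¹)
    free monomer + living end → monomer in chains + living end, rate k2*[living end]*[free monomer] (k = 273 M⁻¹ h⁻¹)
    monomer in chains + living end → free monomer + living end, rate k3*[living end] as long as [monomer in chains] is above zero (k = 1.47 h⁻¹)
    2 initiator → spent initiator A (k = 406 M⁻¹ h⁻¹)
    initiator + impurity → spent initiator B (k = 31000 M⁻¹ h⁻¹)

On the budget, the result of the asked flask reckons to dp 12.5, and that flask gives 13.7. Its living end stands at 0.179 mM, less than the budget by 0.0170 mM, and its 0.00868 mM of spent initiator A took two initiator each, 0.0174 mM. The neighbouring flask, charged with 0.096 mM of initiator, has a budget of 0.0520 mM, so its 7.59 % of monomer in chains reckons to dp 17.5, and that neighbour gives 16.4. In the neighbouring flask the living end stands at 0.0556 mM, above the budget, with 13 % of the impurity still unbound.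

The readings are calculated for substances that don't exist; noise was put on by code.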